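**Strategy.** Labdane numbering is used throughout. Ring A is cut into two three-carbon units, C3–C4–C5 and C10–C1–C2. This exploits two features: the C19 carboxyl on C4, which makes C3–C4–C5 a 2-carboxyallyl unit, and the tetrasubstituted C8=C9 alkene of ring B, whose Z geometry holds the two units close. In the key step PPh3 turns an acyclic Morita–Baylis–Hillman carbonate into an allylic ylide. Its γ-carbon C5 adds to C10 of a tethered dienal (ring B, quaternary centre). Ylide carbon C3 then olefinates aldehyde C2 (ring A). The precursor is an open chain running from C2 to C3 that carries the protected side chain. Resolution fixes C10, and reductive methylation then sets C5 and C4.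

Key step: step 9

Assumption: in step 11 the amine is used as the enantiomer whose less soluble salt is that of the (4aR)-acid.

Step 1
Reactants: 1 pentane-2,4-dione; 2 2-(2-bromoethyl)-2-methyl-1,3-dioxolane
Product: 3 3-[2-(2-methyl-1,3-dioxolan-2-yl)ethyl]pentane-2,4-dione
Conditions: K2CO3, NaI (cat.), acetone, reflux
Reagents that add atoms: none
Why: C-alkylation of the stabilised acetylacetonate with a primary bromide (iodide-assisted SN2) places the protected C11–C13/C16 side chain on the future C9, while the two acetyl groups become C8/C17 and C10/C20.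

Step 2
Reactants: 3 3-[2-(2-methyl-1,3-dioxolan-2-yl)ethyl]pentane-2,4-dione
Product: 4 (Z)-4-oxo-3-[2-(2-methyl-1,3-dioxolan-2-yl)ethyl]pent-2-en-2-yl triflate (OTf cis to the acetyl group)
Conditions: i-Pr2NEt, LiOTf, Tf2O, CH2Cl2, −78 to 0 °C
Reagents that add atoms: triflic anhydride, O=S(=O)(OS(=O)(=O)C(F)(F)F)C(F)(F)F
Why: O-triflation of the lithium-chelated U-shaped enolate of the 1,3-diketone should give the vinylogous acyl triflate with OTf cis to the remaining acetyl group, which fixes the C8=C9 geometry.

Step 3
Reactants: 4 (Z)-enol triflate; 5 but-3-enylzinc bromide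
Product: 6 (Z)-4-methyl-3-[2-(2-methyl-1,3-dioxolan-2-yl)ethyl]octa-3,7-dien-2-one (butenyl chain cis to acetyl)
Conditions: Pd(dppf)Cl2 (cat.), THF, rt to 50 °C
Reagents that add atoms: none
Why: Negishi coupling of an alkenyl triflate with an alkylzinc halide proceeds with retention of alkene geometry and tolerates ketone and ketal, so C7 ends up cis to C10.

Step 4
Reactants: 6 (Z)-dienone; 7 diethyl cyanomethylphosphonate
Product: 8 (2E,4Z)-3,5-dimethyl-4-[2-(2-methyl-1,3-dioxolan-2-yl)ethyl]nona-2,4,8-trienenitrile
Conditions: NaH, THF, 0 °C to reflux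
Reagents that add atoms: none
Why: Horner–Wadsworth–Emmons olefination with the small cyanomethylphosphonate anion is the variant best suited to a hindered methyl ketone and adds C1 and C2; the C1=C10 geometry does not matter because both isomers converge in step 9.

Step 5
Reactants: 8 trienenitrile
Product: 9 (2E,4Z)-3,5-dimethyl-4-[2-(2-methyl-1,3-dioxolan-2-yl)ethyl]nona-2,4,8-trienal
Conditions: i-Bu2AlH, toluene, −78 °C; then aqueous acetate buffer (pH 5), 0 °C
Reagents that add atoms: water, O
Why: Partial reduction of the nitrile to the N-aluminated imine and mild hydrolysis give the dienal without touching the ketal or the alkenes.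

Step 6
Reactants: 9 trienal
Product: 10 (2E,4Z)-3,5-dimethyl-4-[2-(2-methyl-1,3-dioxolan-2-yl)ethyl]octa-2,4-dienedial
Conditions: OsO4 (cat.), NaIO4, 2,6-lutidine, dioxane/H2O, rt
Reagents that add atoms: sodium periodate (oxygen source, relayed by OsO4), [Na+].[O-]I(=O)(=O)=O
Why: Lemieux–Johnson cleavage, in which OsO4 dihydroxylates the unhindered monosubstituted alkene much faster than the electron-poor, crowded dienal alkenes and periodate cleaves the diol to the C5 aldehyde.

Step 7
Reactants: 10 dialdehyde; 11 methyl acrylate
Product: 12 methyl (6Z,8E)-3-hydroxy-6,8-dimethyl-2-methylidene-7-[2-(2-methyl-1,3-dioxolan-2-yl)ethyl]-10-oxodeca-6,8-dienoate (racemic carbinol)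
Conditions: DABCO, MeOH, rt
Reagents that add atoms: none
Why: Morita–Baylis–Hillman reaction, in which the DABCO-derived acrylate enolate adds to the unhindered aliphatic aldehyde C5 rather than to the conjugated β,β-disubstituted dienal and brings in C3, C4 and C19; the new carbinol centre is racemic and is erased in step 9.

Step 8
Reactants: 12 Morita–Baylis–Hillman alcohol
Product: 13 tert-butyl carbonate of 12
Conditions: Boc2O, DMAP (cat.), CH2Cl2, 0 °C to rt
Reagents that add atoms: di-tert-butyl dicarbonate, CC(C)(C)OC(=O)OC(=O)OC(C)(C)C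
Why: DMAP-catalysed carbonate formation turns the allylic alcohol into a leaving group that releases its own base (tert-butoxide) in the next step.

Step 9
Reactants: 13 Morita–Baylis–Hillman carbonate dienal
Product: 16 racemic methyl 4a,6-dimethyl-5-[2-(2-methyl-1,3-dioxolan-2-yl)ethyl]-4,4a,7,8-tetrahydronaphthalene-1-carboxylate, via allylic ylide 14 (not isolated), via ring B ylide aldehyde 15 (not isolated)
Conditions: PPh3 (1.2 equiv), toluene (0.005 M, slow addition of 13), 25 to 80 °C
Reagents that add atoms: none
Why: PPh3 adds to C3 of the carbonate in SN2' fashion, CO2 and tert-butoxide leave, and the tert-butoxide deprotonates the phosphonium salt to the allylic ylide 14. Its γ-carbon C5 adds to the β-carbon C10 of the dienal (6-exo-trig Michael closure of ring B; attack through C3 or at the aldehyde would need eight- or ten-membered rings), a proton moves from C5 to the enolate to give 15, and C3 then olefinates C2 in an intramolecular Wittig reaction (six-membered closure of ring A as a ring-locked cis alkene), the loss of Ph3PO making the sequence irreversible. The closest known reaction type is the [3+3] cyclohexadiene annulation of allylic phosphorus ylides with α,β-unsaturated carbonyl compounds, which also builds quaternary carbons from β,β-disubstituted acceptors, combined with ylide generation from Morita–Baylis–Hillman carbonates and a phosphine. C10 is the only stereocentre that survives (C5 returns to sp2); nothing in 13 biases its faces, so 16 is racemic and is resolved in step 11. The step needs γ- over α-reactivity of the ylide and cyclisation over oligomerisation, which the Z geometry of C8=C9 (C7 cis to C10), the short tether and high dilution secure, and both C1=C10 isomers of 13 converge on 16.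

Step 10
Reactants: 16 racemic triene ester
Product: 17 racemic 4a,6-dimethyl-5-[2-(2-methyl-1,3-dioxolan-2-yl)ethyl]-4,4a,7,8-tetrahydronaphthalene-1-carboxylic acid
Conditions: LiOH, THF/MeOH/H2O, 50 °C; then cold dilute HCl to pH 4
Reagents that add atoms: lithium hydroxide, [Li+].[OH-]
Why: Saponification is easy at this stage because C4 is still sp2 and unhindered, and the mild acidification spares the dioxolane.

Step 11
Reactants: 17 racemic dienoic acid
Product: 18 1-phenylethylammonium salt of the (4aR)-acid (C10 configured as in the target)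
Conditions: 1-phenylethylamine (1 equiv) of the appropriate handedness, EtOAc, crystallisation and recrystallisation to constant rotation
Reagents that add atoms: 1-phenylethylamine, CC(N)c1ccccc1
Why: Classical resolution through diastereomeric ammonium carboxylates, in which crystallisation separates the salt of the (4aR)-acid and so fixes the absolute configuration at C10.

Step 12
Reactants: 18 ammonium salt
Product: 21 (4S,5R,10S)-13-oxo-14,15-dinorlabda-2,8(9)-dien-19-oic acid, via free dienoic acid 19 (not isolated), via ketal acid 20 (not isolated)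
Conditions: Et2O/cold dilute HCl wash; then Li, NH3/THF, t-BuOH (1 equiv), −78 °C; MeI, −78 °C; then 1 M HCl, THF, rt
Reagents that add atoms: iodomethane, CI; water, O
Why: Dissolving-metal (Birch-type) reductive alkylation, in which two electrons and one proton convert the dienoate into the C4 enediolate with C5 protonated on the α face opposite the angular methyl (trans ring fusion), MeI then attacks C4 from the equatorial α face because the β face is blocked by the 1,3-diaxial C10 methyl (carboxyl left axial as C19), and aqueous acid finally removes the dioxolane.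

Step 13
Reactants: 21 dienoic keto acid
Product: 22 (4S,5R,10S)-13-oxo-14,15-dinorlabd-8(9)-en-19-oic acid
Conditions: H2 (1 atm), Pd/C, EtOAc, rt
Reagents that add atoms: none
Why: Heterogeneous hydrogenation saturates the cis-disubstituted C2=C3 alkene, while the tetrasubstituted C8=C9 alkene is inert under these conditions.

Step 14
Reactants: 22 keto acid; 23 triethyl phosphonoacetate
Product: 24 (13E)-15-ethoxy-15-oxolabda-8(9),13-dien-19-oic acid
Conditions: NaH (excess), THF, 0 to 50 °C; dilute HCl work-up; chromatography removes the minor Z isomer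
Reagents that add atoms: none
Why: Horner–Wadsworth–Emmons olefination of the methyl ketone (the hindered carboxylate is a spectator) should give mainly the E-trisubstituted enoate because the ester avoids the larger C12 chain.

Step 15
Reactants: 24 ethyl enoate acid
Product: 25 (13E)-15-hydroxylabda-8(9),13-dien-19-oic acid
Conditions: i-Bu2AlH (excess), CH2Cl2, −78 °C; aqueous potassium sodium tartrate, then dilute HCl
Reagents that add atoms: none
Why: i-Bu2AlH reduces the unhindered conjugated ethyl ester to the allylic alcohol, while the axial neopentyl C19 carboxylate, bound as its aluminium salt, is not reduced at low temperature.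

Step 16
Reactants: 25 hydroxy acid
Product: 26 (13E)-15-acetoxylabda-8(9),13-dien-19-oic acid (target)
Conditions: Ac2O, pyridine, DMAP (cat.), CH2Cl2, 0 °C to rt; aqueous work-up
Reagents that add atoms: acetic anhydride, CC(=O)OC(C)=O
Why: Acylation of the primary allylic alcohol, in which any mixed anhydride formed at the hindered C19 acid is hydrolysed on aqueous work-up.

**Compound list**

1 | pentane-2,4-dione | CC(=O)CC(C)=O | starting material
2 | 2-(2-bromoethyl)-2-methyl-1,3-dioxolane | CC1(CCBr)OCCO1 | starting material
3 | 3-[2-(2-methyl-1,3-dioxolan-2-yl)ethyl]pentane-2,4-dione | CC(=O)C(CCC1(C)OCCO1)C(C)=O | intermediate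
4 | (Z)-4-oxo-3-[2-(2-methyl-1,3-dioxolan-2-yl)ethyl]pent-2-en-2-yl triflate | CC(=O)/C(CCC1(C)OCCO1)=C(/C)OS(=O)(=O)C(F)(F)F | intermediate
5 | but-3-enylzinc bromide | C=CCC[Zn]Br | starting material
6 | (Z)-4-methyl-3-[2-(2-methyl-1,3-dioxolan-2-yl)ethyl]octa-3,7-dien-2-one | CC(=O)/C(CCC1(C)OCCO1)=C(/C)CCC=C | intermediate
7 | diethyl cyanomethylphosphonate | CCOP(=O)(CC#N)OCC | starting material
8 | (2E,4Z)-3,5-dimethyl-4-[2-(2-methyl-1,3-dioxolan-2-yl)ethyl]nona-2,4,8-trienenitrile | N#C/C=C(C)/C(CCC1(C)OCCO1)=C(/C)CCC=C | intermediate
9 | (2E,4Z)-3,5-dimethyl-4-[2-(2-methyl-1,3-dioxolan-2-yl)ethyl]nona-2,4,8-trienal | O=C/C=C(C)/C(CCC1(C)OCCO1)=C(/C)CCC=C | intermediate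
10 | (2E,4Z)-3,5-dimethyl-4-[2-(2-methyl-1,3-dioxolan-2-yl)ethyl]octa-2,4-dienedial | O=C/C=C(C)/C(CCC1(C)OCCO1)=C(/C)CCC=O | intermediate
11 | methyl acrylate | C=CC(=O)OC | starting material
12 | Morita–Baylis–Hillman alcohol (racemic carbinol) | O=C/C=C(C)/C(CCC1(C)OCCO1)=C(/C)CCC(O)C(=C)C(=O)OC | intermediate
13 | tert-butyl carbonate of 12 | O=C/C=C(C)/C(CCC1(C)OCCO1)=C(/C)CCC(OC(=O)OC(C)(C)C)C(=C)C(=O)OC | intermediate
14 | allylic triphenylphosphonium ylide (not isolated) | O=C/C=C(C)/C(CCC1(C)OCCO1)=C(/C)CCC=C(C=P(c1ccccc1)(c1ccccc1)c1ccccc1)C(=O)OC | intermediate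
15 | ring B ylide aldehyde (not isolated, racemic) | O=CCC1(C)C(CCC2(C)OCCO2)=C(C)CCC1=C(C=P(c1ccccc1)(c1ccccc1)c1ccccc1)C(=O)OC | intermediate
16 | racemic bicyclic triene methyl ester | CC1(CCC2=C(C)CCC3=C(C(=O)OC)C=CCC23C)OCCO1 | intermediate
17 | racemic bicyclic triene acid | CC1(CCC2=C(C)CCC3=C(C(=O)O)C=CCC23C)OCCO1 | intermediate
18 | 1-phenylethylammonium salt of the (4aR)-acid (the amine, a single enantiomer, is drawn without its configuration throughout) | CC1(CCC2=C(C)CCC3=C(C(=O)[O-])C=CC[C@]23C)OCCO1.CC([NH3+])c1ccccc1 | intermediate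
19 | (4aR)-triene acid (not isolated) | CC1(CCC2=C(C)CCC3=C(C(=O)O)C=CC[C@]23C)OCCO1 | intermediate
20 | (4S,5R,10S)-13,13-ethylenedioxy-14,15-dinorlabda-2,8(9)-dien-19-oic acid (not isolated) | CC1(CCC2=C(C)CC[C@H]3[C@@](C)(C(=O)O)C=CC[C@]23C)OCCO1 | intermediate
21 | (4S,5R,10S)-13-oxo-14,15-dinorlabda-2,8(9)-dien-19-oic acid | CC(=O)CCC1=C(C)CC[C@H]2[C@@](C)(C(=O)O)C=CC[C@]12C | intermediate
22 | (4S,5R,10S)-13-oxo-14,15-dinorlabd-8(9)-en-19-oic acid | CC(=O)CCC1=C(C)CC[C@H]2[C@@](C)(C(=O)O)CCC[C@]12C | intermediate
23 | triethyl phosphonoacetate | CCOC(=O)CP(=O)(OCC)OCC | starting material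
24 | (13E)-15-ethoxy-15-oxolabda-8(9),13-dien-19-oic acid | CCOC(=O)/C=C(\C)CCC1=C(C)CC[C@H]2[C@@](C)(C(=O)O)CCC[C@]12C | intermediate
25 | (13E)-15-hydroxylabda-8(9),13-dien-19-oic acid | OC/C=C(\C)CCC1=C(C)CC[C@H]2[C@@](C)(C(=O)O)CCC[C@]12C | intermediate
26 | (13E)-15-acetoxylabda-8(9),13-dien-19-oic acid | CC(=O)OC/C=C(\C)CCC1=C(C)CC[C@H]2[C@@](C)(C(=O)O)CCC[C@]12C | target

Total step count: 16. Longest linear sequence: 16 steps, from pentane-2,4-dione.

**Steps most likely to fail**

**Step 9.** Three processes could defeat the ring A closure: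
- The phosphonium salt may lose PPh3 again through vinylogous deprotonation at C6.
- The aldehyde enolate may close a five-membered ring onto C3 with expulsion of the phosphine before the proton shift.
- Addition to the crowded C10 may be too slow for a mild ylide.

The fallback sets out from 13 and returns at 16. It replaces phosphorus by sulfur, which cannot leave under base and allows stronger bases. Sodium benzenesulfinate displaces the carbonate in SN2' fashion to give the allylic sulfone dienal F1. KOt-Bu or DBU in dilute solution then drives the γ-addition of C5 to C10. After the proton shift the α-sulfonyl carbanion C3 adds to aldehyde C2, giving the bicyclic β-hydroxy sulfone F2. Acetylation gives the β-acetoxy sulfone F3. Reductive elimination with Na(Hg) (Julia–Lythgoe olefination) installs C2=C3 and delivers 16.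

**Step 12.** Proton exchange may quench the enediolate before alkylation. Methylation may occur on oxygen or at C2, or the carboxylate may be over-reduced.

The fallback sets out from 19 and returns at 22. It separates reduction from alkylation:
- Li/NH3 with t-BuOH and an NH4Cl quench gives the dihydro acid F4.
- Hydrogenation over Pd/C gives the ring A saturated acid F5.
- Trimethylsilyldiazomethane gives the methyl ester F6.
- Deprotonation with LDA and equatorial methylation with MeI give the quaternary axial ester F7.
- Demethylation with NaSEt in hot DMF (SN2 at the methyl group), followed by 1 M HCl, gives 22.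

**Step 11.** The two diastereomeric salts may co-crystallise or fail to crystallise, so that no enrichment occurs.

The fallback sets out from 17 and returns at 19. It uses covalent diastereomers. DCC/DMAP esterification with (−)-menthol gives two menthyl esters. These are separated by chromatography or crystallisation to give the (4aR)-menthyl ester F8. KOH in aqueous ethanol hydrolyses the still unhindered dienoate to 19.

**Further compounds**

F1 | step 9 | allylic phenyl sulfone dienal | O=C/C=C(C)/C(CCC1(C)OCCO1)=C(/C)CCC=C(CS(=O)(=O)c1ccccc1)C(=O)OC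
F2 | step 9 | bicyclic β-hydroxy sulfone (racemic) | COC(=O)C1=C2CCC(C)=C(CCC3(C)OCCO3)C2(C)CC(O)C1S(=O)(=O)c1ccccc1
F3 | step 9 | bicyclic β-acetoxy sulfone (racemic) | COC(=O)C1=C2CCC(C)=C(CCC3(C)OCCO3)C2(C)CC(OC(C)=O)C1S(=O)(=O)c1ccccc1
F4 | step 12 | trans-fused dihydro acid (C4 epimers) | CC1(CCC2=C(C)CC[C@H]3C(C(=O)O)C=CC[C@]23C)OCCO1
F5 | step 12 | ring A saturated acid (C4 epimers) | CC1(CCC2=C(C)CC[C@H]3C(C(=O)O)CCC[C@]23C)OCCO1
F6 | step 12 | ring A saturated methyl ester (C4 epimers) | CC1(CCC2=C(C)CC[C@H]3C(C(=O)OC)CCC[C@]23C)OCCO1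
F7 | step 12 | methyl (4S,5R,10S)-13,13-ethylenedioxy-14,15-dinorlabd-8(9)-en-19-oate | CC1(CCC2=C(C)CC[C@H]3[C@@](C)(C(=O)OC)CCC[C@]23C)OCCO1
F8 | step 11 | (1R,2S,5R)-menthyl ester of the (4aR)-acid | C[C@@H]1CC[C@H]([C@@H](C1)OC(=O)C1=C2CCC(C)=C(CCC3(C)OCCO3)[C@@]2(C)CC=C1)C(C)C
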